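We read the late level first. E is charged at cE = 0.20 M under held Q, and the flask is the one already followed on Friday.

| flask | E | Q | remark | time |
|---|---|---|---|---|
| Friday's | 0.20 M | 10 mM (held) | the very flask that is asked about, followed so far |  |
| flask | 0.20 M | 10 mM (held) |  | 10 h |

Friday's run (percent of the E charged)

| time / h | X / % | E / % |
|---|---|---|
| 0.250 | 11 | 70 |
| 0.500 | 12 | 42 |
| 1.00 | 29 | 1 |
| 2.00 | 26 | 5 |
| 4.00 | 25 | 0 |

(standard deviation of a reading: 2 percentage points)

- percent here means E units held: one D counts as two
- what is said of X includes D
- E is a solid; its amount is given per volume of the solution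
- at the start none of G is dissolved
- steps thought possible: Q <-> G; L + G -> X; X <-> J; L + X <-> D; E <-> L
- at the start none of E is in solution
- in an amount of X, one D counts as one X

- time, not beyond 10 h, at which the flask holds most X
- the amount of X, in percent of the E charged, at that time
- earliest time at which at least nineteen twentieths of that best amount are there
- latest time at which they still are

The curve can be drawn from these readings. E starts by falling about 1.12 h⁻¹ of the charge, and that line reaches zero at a knee near 0.875 h; E reads 1 % at 1.00 h. X climbs on average 0.290 h⁻¹ of the charge up to its highest reading, 29 % at 1.00 h, just past that knee. It then runs into a level of 25.5 %, the mean of the last two readings.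

We carry the kept share, the late level of X over its peak, 0.879, a reading with the scatter of 2 percentage points on each reading behind it. For a curve that falls from a peak to a level, a kept share under 0.950, the part of the best that the asked window demands, means the window closes on the fall, not on the level. Our own line, that part of the highest reading, is 27.5 %, and the reading of 26 % at 2.00 h is already lower, so we expect the peak near the knee and the close before 2.00 h.

The forecast gives a best of 27.5 % at 1.2 h, with the window from 0.9 h to 2.5 h, and adds “That late edge is poorly fixed”. Its close lies later than ours.

    Q ⇌ G, rate k1*(csat - [G]) (kL = 0.0620 s⁻¹)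
    L + G → X (k = 0.140 M⁻¹ s⁻¹)
    X ⇌ J (K = 3.10, k = 0.00330 s⁻¹)
    L + X ⇌ D, settled at all times (K = 14.0 M⁻¹)
    E ⇌ L, rate k5*(cs5 - [L]) while solid is left; crystals form when [L] > cs5 (solubility = 0.120 M, k = 7.30 × 10⁻⁴ s⁻¹)

The flask peaks at 0.966 h with 29.7 %, and the window runs from 0.870 h to 1.16 h, against the forecast's 2.5 h. At 1.45 h X stands at 26.1 %, under the new line of 28.2 %. The neighbour flask, left until 4.0 h, reached 29.7 %, for which the kept share gives 26.1 %, and it ends at 24.4 %.

(The numbers in the tables come from a simulation for an exercise, and the scatter is random.)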